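**Plan**
- Retrosynthesis: open the γ-lactone (O–C16/C19) last, cut C12–C13 (sp3–sp2 Suzuki–Miyaura) into bicyclic core 23 and peroxide fragment 35, then cut C7–C8 and C9–C10 of ring B in one Diels–Alder step.
- Enabling feature: the C4 carboxyl carbon and the C6 oxygen sit 1,3 across C5, so they can be tied as a γ-enol lactone. This locks the diene C7=C6–C5=C10 s-cis, puts the carboxyl in the diene plane and leaves the C4 methyl as the only face-differentiating group.
- Forward, core: ring A with C4 set by a chiral lithio-enamine methylation, then the lactone-locked diene, then [4+2] with methyl buta-2,3-dienoate to close ring B and set C10. C9 follows by kinetic protonation, C8 by radical hydration, C5/C6 by methanolysis and SmI2 reduction.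
- Forward, fragment: a catalytic aldol sets C16, an Evans–Tishchenko reduction sets C14 (1,3-anti), SN2 ring closure by a hydroperoxy ketal inverts C14 and forms the 1,2-dioxane, and a peroxycarbenium alkylation sets C17 trans to O–C16.
- Endgame: hydroboration/Suzuki–Miyaura union, then acid lactonization to the trans-fused peroxy-lactone.

Key step: step 8

Remarks. Numbering in names: decalin C1–C10 as in labdanes (ring A C1–C5, C10; ring B C5–C10). C4 carries CH3 and the carboxyl, C8 carries CH3 and OH, C10 carries CH3. The chain on C9 is C11, C12, C13 (bearing =CH2), C14 (CH–OO), C15, C16 (CH–O of the lactone), C17 (C(CH3)–OO), C18, C19 (lactone C=O). α is the face opposite the C10 methyl. The target SMILES is read as written: the γ-lactone is trans-fused to the 1,2-dioxane (H on C16 anti to CH3 on C17) and the C14 substituent is axial; the route is built for exactly this relative configuration. In steps 2 and 16 the absolute sense is fixed by the antipode of auxiliary or ligand; the one giving the stated configuration is used.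

Step 1
Reactants: 1 methyl 2-oxocyclohexane-1-carboxylate; 2 D-valine tert-butyl ester
Product: 3 methyl 2-{[(2R)-1-tert-butoxy-3-methyl-1-oxobutan-2-yl]amino}cyclohex-1-ene-1-carboxylate
Conditions: TsOH (cat.), benzene, reflux, Dean–Stark
Reagents that add atoms: none
Why: Condensation of the β-keto ester with the primary amine under azeotropic dehydration gives the hydrogen-bonded enamino ester (enamine formation).

Step 2
Reactants: 3 methyl 2-{[(2R)-1-tert-butoxy-3-methyl-1-oxobutan-2-yl]amino}cyclohex-1-ene-1-carboxylate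
Product: 6 methyl (1R)-1-methyl-2-oxocyclohexane-1-carboxylate, via lithio-enamine 4 (not isolated), via C-methylated imine 5 (not isolated)
Conditions: LiN(i-Pr)2, toluene, −78 °C; MeI with THF as donor ligand (medium chosen for the R face), −78 → −20 °C; then 1 M HCl, rt
Reagents that add atoms: methyl iodide, CI; water, O
Why: Chiral lithio-enamine alkylation, in which lithium chelated by the valine ester carbonyl exposes one face of the aza-enolate to methyl iodide so that the quaternary centre (later C4) should form as R, and acid hydrolysis then releases the ketone and the auxiliary.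

Step 3
Reactants: 6 methyl (1R)-1-methyl-2-oxocyclohexane-1-carboxylate
Product: 8 methyl (1R)-1,3-dimethyl-2-oxocyclohexane-1-carboxylate (mixture at C3), via lithium enolate 7 (not isolated)
Conditions: LiN(i-Pr)2, THF, −78 °C; MeI, −78 → 0 °C
Reagents that add atoms: methyl iodide, CI
Why: Kinetic enolate alkylation at the only enolizable α-carbon installs the future C10 methyl, and its configuration is irrelevant because this carbon becomes sp2 in step 4.

Step 4
Reactants: 8 methyl (1R)-1,3-dimethyl-2-oxocyclohexane-1-carboxylate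
Product: 10 methyl (1R)-1,3-dimethyl-2-{[(trifluoromethyl)sulfonyl]oxy}cyclohex-2-ene-1-carboxylate, via potassium enolate 9 (not isolated)
Conditions: KN(SiMe3)2, THF, −78 → 0 °C; PhNTf2, 0 °C → rt
Reagents that add atoms: N-phenylbis(trifluoromethanesulfonimide), O=S(=O)(N(c1ccccc1)S(=O)(=O)C(F)(F)F)C(F)(F)F
Why: Enolization is possible only toward the methyl-bearing carbon, and O-sulfonylation of that enolate gives the tetrasubstituted enol triflate (enol triflate formation).

Step 5
Reactants: 10 methyl (1R)-1,3-dimethyl-2-{[(trifluoromethyl)sulfonyl]oxy}cyclohex-2-ene-1-carboxylate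
Product: 11 methyl (1R)-1,3-dimethyl-2-[(trimethylsilyl)ethynyl]cyclohex-2-ene-1-carboxylate
Conditions: PdCl2(PPh3)2 (5 mol%), CuI (10 mol%), Et3N, DMF, 60 °C
Reagents that add atoms: ethynyltrimethylsilane, C#C[Si](C)(C)C
Why: Sonogashira coupling of a hindered cyclohexenyl triflate, a reaction well known for 2,6,6-trisubstituted cyclohexenyl triflates.

Step 6
Reactants: 11 methyl (1R)-1,3-dimethyl-2-[(trimethylsilyl)ethynyl]cyclohex-2-ene-1-carboxylate
Product: 12 (1R)-2-ethynyl-1,3-dimethylcyclohex-2-ene-1-carboxylic acid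
Conditions: KOH, MeOH–H2O (4:1), 65 °C; then 1 M HCl
Reagents that add atoms: potassium hydroxide, [K+].[OH-]
Why: Hydroxide in methanol cleaves the alkynyl C–Si bond and saponifies the hindered ester, and the quaternary C4 cannot epimerize.

Step 7
Reactants: 12 (1R)-2-ethynyl-1,3-dimethylcyclohex-2-ene-1-carboxylic acid
Product: 13 (7aR)-4,7a-dimethyl-3-methylidene-5,6,7,7a-tetrahydro-2-benzofuran-1(3H)-one (lactone-locked diene)
Conditions: AuCl(PPh3) (2 mol%), AgOTf (2 mol%), CH2Cl2, rt; used at once
Reagents that add atoms: none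
Why: Gold-catalysed cycloisomerization of a 4-alkynoic acid (5-exo-dig anti-addition of the carboxyl to the activated terminal alkyne, then protodeauration) gives the γ-methylene enol lactone and thereby the s-cis-locked diene C7=C6–C5=C10.

Step 8
Reactants: 13 (7aR)-4,7a-dimethyl-3-methylidene-5,6,7,7a-tetrahydro-2-benzofuran-1(3H)-one; 14 methyl buta-2,3-dienoate
Product: 15 tricyclic enol lactone (ring B closed; lactone C4-carboxyl to O–C6 with C5=C6; 8-methylidene; CO2Me on C9 as both epimers; 4β-CH3; 10β-CH3)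
Conditions: 14 (3 equiv), BHT (cat.), toluene, 70 °C, sealed tube
Reagents that add atoms: none
Why: A concerted, asynchronous [4π+2π] Diels–Alder cycloaddition joins the exocyclic diene C7=C6–C5=C10 of 13 to the ester-conjugated C8=C9 bond of the allenoate, forming C7–C8 and C9–C10 at once; the closest known reaction type is the cycloaddition of outer-ring (exocyclic) heterocyclic dienes and of 1-vinyl-2,6,6-trimethylcyclohexene with acetylenic or allenic esters. Ring B is closed by intermolecular suprafacial [4+2] annulation onto ring A, which is possible because the γ-enol-lactone ring (C4–C(=O)–O–C6, spanning C5) holds the diene s-cis. The new quaternary centre C10 is set by the C4 methyl group, the angular substituent of the bicyclic diene, which blocks its face so that the dienophile should add anti and the C10 methyl ends cis to the C4 methyl (4β,10β). C9 forms as an endo/exo mixture that is not needed, since step 9 converges both epimers. Regioselectivity should follow from the largest HOMO coefficient at the unsubstituted terminus C7 (acyloxy donor on C6, two alkyl donors on C10), which bonds to the electrophilic central allene carbon while the lagging C9–C10 bond tolerates the hindered terminus; chemoselectivity for the conjugated allene double bond follows from its LUMO.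

Step 9
Reactants: 15 tricyclic enol lactone (C9 epimers)
Product: 17 tricyclic enol lactone with 9α-H and 9β-CO2Me (single C9 epimer), via lithium ester dienolate 16 (not isolated)
Conditions: LiN(i-Pr)2 (1.1 equiv), THF, −78 °C; then AcOH, −78 °C
Reagents that add atoms: none
Why: Deprotonation at C9 (α to the ester and allylic) gives one dienolate from both epimers, and kinetic α-protonation from the face opposite the C10 methyl should give the 9α-H epimer (stereoconvergent kinetic protonation of an ester dienolate).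

Step 10
Reactants: 17 tricyclic enol lactone with 9α-H and 9β-CO2Me
Product: 18 tricyclic enol lactone with 8α-OH and 8β-CH3 (9β-CO2Me retained)
Conditions: Mn(dpm)3 (10 mol%), PhSiH3, O2 (1 atm), i-PrOH–CH2Cl2, 0 °C
Reagents that add atoms: dioxygen, O=O
Why: Mukaiyama hydration (hydrogen-atom transfer to the 1,1-disubstituted alkene, then trapping of the tertiary C8 radical by O2) is Markovnikov-selective, and O2 should approach from the α face away from the C10 methyl and the C9 ester to give 8α-OH/8β-CH3, while the tetrasubstituted enol-lactone alkene is inert.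

Step 11
Reactants: 18 tricyclic enol lactone with 8α-OH and 8β-CH3
Product: 19 keto diester (4α-CO2Me; 4β-CH3; 5α-H; 6-oxo; 8α-OH; 8β-CH3; 9β-CO2Me; 10β-CH3; trans-decalin)
Conditions: K2CO3 (0.2 equiv), MeOH, 0 °C
Reagents that add atoms: methanol, CO
Why: Methanolysis of the enol lactone (acyl transfer from an enol ester) removes the temporary ring, unveils the C4 methyl ester and a C6 enolate, and protonation at C5 from the α face (opposite the C4 and C10 methyls) should give the trans-decalin, which is also the thermodynamic isomer.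

Step 12
Reactants: 19 keto diester
Product: 20 diol diester (6α-OH; 8α-OH; 9β-CO2Me; 4α-CO2Me)
Conditions: SmI2 (4 equiv), THF–H2O, 0 °C → rt
Reagents that add atoms: none
Why: Single-electron (ketyl) reduction with protonation under thermodynamic control should give the equatorial 6α-alcohol, helped by samarium bridging O6 and the 8α-hydroxyl, whereas hydride reagents would attack from the α face and give the axial 6β-alcohol.

Step 13
Reactants: 20 diol diester
Product: 21 triol ester (9β-CH2OH; 6α-OH; 8α-OH; 4α-CO2Me)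
Conditions: LiBH4, THF with MeOH (1 equiv), 0 °C → rt
Reagents that add atoms: none
Why: β-Hydroxy-directed borohydride reduction, in which the alkoxyborohydride formed at 8-OH delivers hydride to the C9 ester through a six-membered transition state while the α-quaternary C4 ester, lacking such delivery, should survive.

Step 14
Reactants: 21 triol ester
Product: 22 hydroxy aldehyde (9β-CHO; 6α-OH; 8α-OH; 4α-CO2Me)
Conditions: TEMPO (10 mol%), PhI(OAc)2, CH2Cl2, rt
Reagents that add atoms: none
Why: Oxoammonium (TEMPO) oxidation is selective for the primary alcohol over the hindered secondary and the tertiary alcohol.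

Step 15
Reactants: 22 hydroxy aldehyde
Product: 23 vinyl core (9β-CH=CH2; 6α-OH; 8α-OH; 4α-CO2Me)
Conditions: Ph3PCH3Br, KOtBu, THF, 0 °C; then 22, −78 → 0 °C
Reagents that add atoms: methyltriphenylphosphonium bromide, C[P+](c1ccccc1)(c1ccccc1)c1ccccc1.[Br-]
Why: Wittig methylenation of the aldehyde is fast at low temperature, and the ylide is too weak a base to trigger retro-aldol cleavage of the β-hydroxy aldehyde.

Step 16
Reactants: 24 4-(trimethylsilyl)but-3-yn-2-one; 25 methacrolein
Product: 26 (5S)-5-hydroxy-6-methyl-1-(trimethylsilyl)hept-6-en-1-yn-3-one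
Conditions: ZnEt2 (10 mol%), ProPhenol (5 mol%; antipode chosen for the S carbinol), 4 Å MS, THF, 0 °C
Reagents that add atoms: none
Why: Direct catalytic asymmetric aldol addition of a methyl ynone under a dinuclear zinc–ProPhenol catalyst, the ligand controlling the aldehyde face so that C16 should form as S.

Step 17
Reactants: 26 (5S)-5-hydroxy-6-methyl-1-(trimethylsilyl)hept-6-en-1-yn-3-one
Product: 27 (3S,5S)-3-hydroxy-6-methyl-1-(trimethylsilyl)hept-6-en-1-yn-5-yl acetate
Conditions: SmI2 (20 mol%), CH3CHO (5 equiv), THF, −10 °C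
Reagents that add atoms: acetaldehyde, CC=O
Why: Evans–Tishchenko reduction, in which intramolecular hydride transfer within the samarium-bound hemiacetal gives the 1,3-anti diol monoester; this sets C14 and leaves the acetate on O–C16 and the free hydroxyl on C14.

Step 18
Reactants: 27 (3S,5S)-3-hydroxy-6-methyl-1-(trimethylsilyl)hept-6-en-1-yn-5-yl acetate
Product: 28 (3S,5S)-3-hydroxy-6-methylhept-6-en-1-yn-5-yl acetate
Conditions: AgNO3 (10 mol%), acetone–H2O, rt
Reagents that add atoms: none
Why: Silver-catalysed protodesilylation of the alkynylsilane runs under neutral conditions, which avoids 1,3-acetyl migration.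

Step 19
Reactants: 28 (3S,5S)-3-hydroxy-6-methylhept-6-en-1-yn-5-yl acetate
Product: 29 (3S,5S)-6-methyl-3-[(methylsulfonyl)oxy]hept-6-en-1-yn-5-yl acetate
Conditions: MsCl, Et3N, CH2Cl2, −20 °C
Reagents that add atoms: methanesulfonyl chloride, CS(=O)(=O)Cl
Why: O-Sulfonylation of the secondary propargylic alcohol proceeds with retention and provides the leaving group for the later SN2 ring closure.

Step 20
Reactants: 29 (3S,5S)-6-methyl-3-[(methylsulfonyl)oxy]hept-6-en-1-yn-5-yl acetate
Product: 31 (3S,5S)-2-bromo-6-methyl-3-[(methylsulfonyl)oxy]hepta-1,6-dien-5-yl acetate, via (Z)-2-bromoalkenyl-9-BBN 30 (not isolated)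
Conditions: B-Br-9-BBN (1.2 equiv), CH2Cl2, 0 °C; then AcOH, 0 °C → rt
Reagents that add atoms: B-bromo-9-borabicyclo[3.3.1]nonane, BrB1C2CCCC1CCC2
Why: Haloboration adds B–Br syn across the terminal alkyne with bromine on the internal carbon, and protodeboronation with acetic acid gives the 2-bromo-1-alkene while alkenes and esters are left alone.

Step 21
Reactants: 31 (3S,5S)-2-bromo-6-methyl-3-[(methylsulfonyl)oxy]hepta-1,6-dien-5-yl acetate
Product: 32 (3S,5S)-6-bromo-5-[(methylsulfonyl)oxy]-2-oxohept-6-en-3-yl acetate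
Conditions: O3, CH2Cl2, −78 °C (Sudan red end point); then Me2S, −78 °C → rt
Reagents that add atoms: ozone, [O-][O+]=O
Why: Ozonolysis with reductive work-up is selective for the electron-richer 1,1-dialkyl alkene, the bromoalkene being strongly deactivated.

Step 22
Reactants: 32 (3S,5S)-6-bromo-5-[(methylsulfonyl)oxy]-2-oxohept-6-en-3-yl acetate
Product: 34 (4S,6R)-6-(1-bromoethenyl)-3-methoxy-3-methyl-1,2-dioxan-4-yl acetate (mixture at C3), via hydroperoxy methyl ketal 33 (not isolated)
Conditions: H2O2 (ethereal), HC(OMe)3, MeOH, CSA (cat.), rt; then Cs2CO3, DMF, 0 °C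
Reagents that add atoms: hydrogen peroxide, OO; trimethyl orthoformate, COC(OC)OC
Why: Acid-catalysed perketalization (ketone to dimethyl ketal to α-methoxy hydroperoxide) is followed by intramolecular 6-exo-tet SN2 alkylation of the hydroperoxide anion at the activated mesylate, which inverts C14 to R and closes the 1,2-dioxane.

Step 23
Reactants: 34 (4S,6R)-6-(1-bromoethenyl)-3-methoxy-3-methyl-1,2-dioxan-4-yl acetate
Product: 35 methyl 2-[(3R,4S,6R)-4-(acetyloxy)-6-(1-bromoethenyl)-3-methyl-1,2-dioxan-3-yl]acetate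
Conditions: CH2=C(OMe)OSiMe3, TMSOTf, CH2Cl2, −78 °C
Reagents that add atoms: 1-methoxy-1-(trimethylsilyloxy)ethene, C=C(OC)O[Si](C)(C)C
Why: Lewis-acid ionization of the peroxyketal gives a peroxycarbenium ion that the silyl ketene acetal captures (Mukaiyama-type substitution of a 3-alkoxy-1,2-dioxane), and participation of the neighbouring C16 acetate should direct attack anti, placing the new CH2CO2Me trans to O–C16 (17R).

Step 24
Reactants: 23 vinyl core; 35 methyl 2-[(3R,4S,6R)-4-(acetyloxy)-6-(1-bromoethenyl)-3-methyl-1,2-dioxan-3-yl]acetate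
Product: 37 coupled acetate (C12 of the core bonded to C13; C13=CH2; dioxane with 16-OAc and 17-CH2CO2Me), via B-alkyl-9-BBN 36 (not isolated)
Conditions: 9-BBN (3 equiv), THF, 0 °C → rt; then aq. K3PO4, 35, Pd(dppf)Cl2 (10 mol%), AsPh3 (10 mol%), DMF, rt
Reagents that add atoms: none
Why: Anti-Markovnikov hydroboration of the vinyl group followed by B-alkyl Suzuki–Miyaura sp3–sp2 coupling with the 2-bromo-1-alkene forms C12–C13 and the 1,1-disubstituted alkene, dialkyl peroxides being known to tolerate palladium-catalysed cross-coupling at room temperature.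

Step 25
Reactants: 37 coupled acetate
Product: 39 target CNP0162504.1, via hydroxy ester 38 (not isolated)
Conditions: TsOH·H2O (0.2 equiv), MeOH, rt; then evaporation, CSA (cat.), toluene, 4 Å MS, 40 °C
Reagents that add atoms: none
Why: Acid-catalysed transesterification removes the acetate, and the γ-hydroxy ester then lactonizes (5-exo-trig acyl substitution) to the trans-fused lactone because O–C16 and the C17 CH2CO2Me are trans-diequatorial; no stereocentre is touched and the hindered C4 ester should not lactonize onto 6-OH.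

**Compound list**
1 | methyl 2-oxocyclohexane-1-carboxylate | COC(=O)C1CCCCC1=O | starting material
2 | D-valine tert-butyl ester | CC(C)[C@@H](N)C(=O)OC(C)(C)C | starting material
3 | methyl 2-{[(2R)-1-tert-butoxy-3-methyl-1-oxobutan-2-yl]amino}cyclohex-1-ene-1-carboxylate | COC(=O)C1=C(N[C@H](C(C)C)C(=O)OC(C)(C)C)CCCC1 | intermediate
4 | N-lithio derivative of 3 (lithio-enamine) | COC(=O)C1=C(N([Li])[C@H](C(C)C)C(=O)OC(C)(C)C)CCCC1 | intermediate (not isolated)
5 | methyl (1R)-2-{[(2R)-1-tert-butoxy-3-methyl-1-oxobutan-2-yl]imino}-1-methylcyclohexane-1-carboxylate | C1CCC[C@@](C)(C(=O)OC)C1=N[C@H](C(C)C)C(=O)OC(C)(C)C | intermediate (not isolated)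
6 | methyl (1R)-1-methyl-2-oxocyclohexane-1-carboxylate | C1CCC[C@@](C)(C(=O)OC)C1=O | intermediate
7 | lithium enolate of 6 (O-lithio, C2=C3) | C=1CCC[C@@](C)(C(=O)OC)C=1O[Li] | intermediate (not isolated)
8 | methyl (1R)-1,3-dimethyl-2-oxocyclohexane-1-carboxylate (mixture at C3) | CC1CCC[C@@](C)(C(=O)OC)C1=O | intermediate
9 | potassium enolate of 8 (O-potassio, C2=C3) | CC=1CCC[C@@](C)(C(=O)OC)C=1O[K] | intermediate (not isolated)
10 | methyl (1R)-1,3-dimethyl-2-{[(trifluoromethyl)sulfonyl]oxy}cyclohex-2-ene-1-carboxylate | CC=1CCC[C@@](C)(C(=O)OC)C=1OS(=O)(=O)C(F)(F)F | intermediate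
11 | methyl (1R)-1,3-dimethyl-2-[(trimethylsilyl)ethynyl]cyclohex-2-ene-1-carboxylate | CC=1CCC[C@@](C)(C(=O)OC)C=1C#C[Si](C)(C)C | intermediate
12 | (1R)-2-ethynyl-1,3-dimethylcyclohex-2-ene-1-carboxylic acid | CC=1CCC[C@@](C)(C(=O)O)C=1C#C | intermediate
13 | (7aR)-4,7a-dimethyl-3-methylidene-5,6,7,7a-tetrahydro-2-benzofuran-1(3H)-one | CC=1CCC[C@@]2(C)C(=O)OC(=C)C=12 | intermediate
14 | methyl buta-2,3-dienoate | C=C=CC(=O)OC | starting material
15 | tricyclic enol lactone: lactone from the C4 carboxyl to O–C6 (C5=C6); 8-methylidene; CO2Me on C9 (both epimers); 4β-CH3; 10β-CH3 | COC(=O)C1[C@@]2(C)CCC[C@@](C)(C(=O)O3)C2=C3CC1=C | intermediate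
16 | lithium ester dienolate of 15 (C9=C(OLi)OMe) | COC(O[Li])=C1[C@@]2(C)CCC[C@@](C)(C(=O)O3)C2=C3CC1=C | intermediate (not isolated)
17 | 9α-H, 9β-CO2Me epimer of 15 | COC(=O)[C@@H]1[C@@]2(C)CCC[C@@](C)(C(=O)O3)C2=C3CC1=C | intermediate
18 | 8α-hydroxy-8β-methyl tricyclic enol lactone (9β-CO2Me) | COC(=O)[C@@H]1[C@@]2(C)CCC[C@@](C)(C(=O)O3)C2=C3C[C@@]1(C)O | intermediate
19 | keto diester: 4α-CO2Me, 4β-CH3, 5α-H, 6-oxo, 8α-OH, 8β-CH3, 9β-CO2Me, 10β-CH3 | COC(=O)[C@@H]1[C@@]2(C)CCC[C@@](C)(C(=O)OC)[C@@H]2C(=O)C[C@@]1(C)O | intermediate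
20 | diol diester: as 19 with 6α-OH | COC(=O)[C@@H]1[C@@]2(C)CCC[C@@](C)(C(=O)OC)[C@@H]2[C@@H](O)C[C@@]1(C)O | intermediate
21 | triol ester: 9β-CH2OH, 6α-OH, 8α-OH, 4α-CO2Me | OC[C@@H]1[C@@]2(C)CCC[C@@](C)(C(=O)OC)[C@@H]2[C@@H](O)C[C@@]1(C)O | intermediate
22 | hydroxy aldehyde: 9β-CHO, 6α-OH, 8α-OH, 4α-CO2Me | O=C[C@@H]1[C@@]2(C)CCC[C@@](C)(C(=O)OC)[C@@H]2[C@@H](O)C[C@@]1(C)O | intermediate
23 | vinyl core: 9β-CH=CH2, 6α-OH, 8α-OH, 4α-CO2Me | C=C[C@@H]1[C@@]2(C)CCC[C@@](C)(C(=O)OC)[C@@H]2[C@@H](O)C[C@@]1(C)O | intermediate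
24 | 4-(trimethylsilyl)but-3-yn-2-one | CC(=O)C#C[Si](C)(C)C | starting material
25 | methacrolein (2-methylprop-2-enal) | CC(=C)C=O | starting material
26 | (5S)-5-hydroxy-6-methyl-1-(trimethylsilyl)hept-6-en-1-yn-3-one | C[Si](C)(C)C#CC(=O)C[C@H](O)C(C)=C | intermediate
27 | (3S,5S)-3-hydroxy-6-methyl-1-(trimethylsilyl)hept-6-en-1-yn-5-yl acetate | C[Si](C)(C)C#C[C@@H](O)C[C@H](OC(C)=O)C(C)=C | intermediate
28 | (3S,5S)-3-hydroxy-6-methylhept-6-en-1-yn-5-yl acetate | C#C[C@@H](O)C[C@H](OC(C)=O)C(C)=C | intermediate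
29 | (3S,5S)-6-methyl-3-[(methylsulfonyl)oxy]hept-6-en-1-yn-5-yl acetate | C#C[C@@H](OS(C)(=O)=O)C[C@H](OC(C)=O)C(C)=C | intermediate
30 | (Z)-2-bromoalkenyl-9-BBN from 29 (Br on C2, boron on C1) | Br/C(=C\B1C2CCCC1CCC2)[C@@H](OS(C)(=O)=O)C[C@H](OC(C)=O)C(C)=C | intermediate (not isolated)
31 | (3S,5S)-2-bromo-6-methyl-3-[(methylsulfonyl)oxy]hepta-1,6-dien-5-yl acetate | C=C(Br)[C@@H](OS(C)(=O)=O)C[C@H](OC(C)=O)C(C)=C | intermediate
32 | (3S,5S)-6-bromo-5-[(methylsulfonyl)oxy]-2-oxohept-6-en-3-yl acetate | C=C(Br)[C@@H](OS(C)(=O)=O)C[C@H](OC(C)=O)C(C)=O | intermediate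
33 | (3S,5S)-6-bromo-2-hydroperoxy-2-methoxy-5-[(methylsulfonyl)oxy]hept-6-en-3-yl acetate (mixture at C2) | C=C(Br)[C@@H](OS(C)(=O)=O)C[C@H](OC(C)=O)C(C)(OC)OO | intermediate (not isolated)
34 | (4S,6R)-6-(1-bromoethenyl)-3-methoxy-3-methyl-1,2-dioxan-4-yl acetate (mixture at C3) | C=C(Br)[C@H]1C[C@H](OC(C)=O)C(C)(OC)OO1 | intermediate
35 | methyl 2-[(3R,4S,6R)-4-(acetyloxy)-6-(1-bromoethenyl)-3-methyl-1,2-dioxan-3-yl]acetate | C=C(Br)[C@H]1C[C@H](OC(C)=O)[C@@](C)(CC(=O)OC)OO1 | intermediate
36 | B-alkyl-9-BBN from 23 (boron on C12) | C1CCC2CCCC1B2CC[C@@H]3[C@@]4(C)CCC[C@@](C)(C(=O)OC)[C@@H]4[C@@H](O)C[C@@]3(C)O | intermediate (not isolated)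
37 | coupled acetate: core 23 joined C12–C13; C13=CH2; (3R,4S,6R)-4-acetoxy-3-(2-methoxy-2-oxoethyl)-3-methyl-1,2-dioxan-6-yl on C13 | C=C(CC[C@@H]1[C@@]2(C)CCC[C@@](C)(C(=O)OC)[C@@H]2[C@@H](O)C[C@@]1(C)O)[C@H]1C[C@H](OC(C)=O)[C@@](C)(CC(=O)OC)OO1 | intermediate
38 | hydroxy ester: 37 with free 16-OH | C=C(CC[C@@H]1[C@@]2(C)CCC[C@@](C)(C(=O)OC)[C@@H]2[C@@H](O)C[C@@]1(C)O)[C@H]1C[C@H](O)[C@@](C)(CC(=O)OC)OO1 | intermediate (not isolated)
39 | CNP0162504.1 | C=C(CC[C@@H]1[C@@]2(C)CCC[C@@](C)(C(=O)OC)[C@@H]2[C@@H](O)C[C@@]1(C)O)[C@H]1C[C@@H]2OC(=O)C[C@@]2(C)OO1 | target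

**Totals**
Total step count: 25. Longest linear sequence: 17 steps (steps 1–15, then 24 and 25); the fragment branch is steps 16–23.

**Steps most likely to fail**

Step 8. At the temperature the cycloaddition needs, the rigid s-cis diene may instead undergo a 1,5-hydrogen shift from the C10 methyl to C7 or oligomerize, and facial selectivity may erode. The fallback sets out from 10 and gives up the lactone lock. Stille coupling of 10 with tributyl(1-ethoxyvinyl)stannane (PdCl2(PPh3)2, LiCl, dioxane, 90 °C) should give the open 2-ethoxydiene methyl (1R)-2-(1-ethoxyethenyl)-1,3-dimethylcyclohex-2-ene-1-carboxylate F1. Its twisted ground state does not hold the methyl hydrogens over C7, and it allows Lewis-acid activation of 14 (Me2AlCl, CH2Cl2, −40 °C). The cycloadduct, the 6-ethoxy-5-ene 8-methylidene diester F2 (C9 epimers), is taken through the protonation of step 9 to the 9β-ester F3 and the hydration of step 10 to the 8α-hydroxy enol ether F4. Mild hydrolysis of the enol ether (oxalic acid, wet THF) then returns the route at 19.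

Step 22. Acetyl transfer from O–C16 to the hydroperoxide anion, or base-induced elimination of the mesylate, may outrun the ring closure. The fallback sets out from 31 and reverses the order of the two C–O bond formations. Intermolecular SN2 displacement with 2-methoxypropan-2-yl hydroperoxide (CsOH, DMF, 0 °C) should give, with inversion, (3R,5S)-2-bromo-3-[(2-methoxypropan-2-yl)peroxy]-6-methylhepta-1,6-dien-5-yl acetate F5. Ozonolysis as in step 21 gives (3S,5R)-6-bromo-5-[(2-methoxypropan-2-yl)peroxy]-2-oxohept-6-en-3-yl acetate F6. CSA in MeOH with HC(OMe)3 then unmasks the C14 hydroperoxide, which adds to the C17 ketone and is trapped as the cyclic methyl ketal, returning the route at 34.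

Step 24. Zerovalent palladium or residual borane may cleave the O–O bond or ionize the allylic C14–O bond of the peroxide. The fallback sets out from 28 and moves the cross-coupling ahead of all peroxide chemistry.
- Silylation (Et3SiCl, imidazole) gives (3S,5S)-6-methyl-3-(triethylsilyloxy)hept-6-en-1-yn-5-yl acetate F7.
- Haloboration as in step 20 gives (3S,5S)-2-bromo-6-methyl-3-(triethylsilyloxy)hepta-1,6-dien-5-yl acetate F8.
- Ozonolysis as in step 21 gives (3S,5S)-6-bromo-2-oxo-5-(triethylsilyloxy)hept-6-en-3-yl acetate F9.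
- Coupling of F9 with 36 under the conditions of step 24 gives the coupled silyloxy ketone F10.
- HF·pyridine frees the C14 allylic alcohol F11, and MsCl/Et3N at −40 °C gives the C14 allylic mesylate F12, which is used crude.
- The conditions of step 22 lead through the hydroperoxy ketal F13 to the core-bound methoxy dioxane F14, and the conditions of step 23 return the route at 37.

Further compounds
F1 | step 8 | methyl (1R)-2-(1-ethoxyethenyl)-1,3-dimethylcyclohex-2-ene-1-carboxylate | CC=1CCC[C@@](C)(C(=O)OC)C=1C(=C)OCC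
F2 | step 8 | Diels–Alder adduct of F1 and 14: 6-ethoxy-5-ene, 8-methylidene, 4α-CO2Me, CO2Me on C9 (both epimers) | COC(=O)C1[C@@]2(C)CCC[C@@](C)(C(=O)OC)C2=C(OCC)CC1=C
F3 | step 8 | 9α-H, 9β-CO2Me epimer of F2 | COC(=O)[C@@H]1[C@@]2(C)CCC[C@@](C)(C(=O)OC)C2=C(OCC)CC1=C
F4 | step 8 | 8α-hydroxy-8β-methyl derivative of F3 (6-ethoxy-5-ene retained) | COC(=O)[C@@H]1[C@@]2(C)CCC[C@@](C)(C(=O)OC)C2=C(OCC)C[C@@]1(C)O
F5 | step 22 | (3R,5S)-2-bromo-3-[(2-methoxypropan-2-yl)peroxy]-6-methylhepta-1,6-dien-5-yl acetate | C=C(Br)[C@H](OOC(C)(C)OC)C[C@H](OC(C)=O)C(C)=C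
F6 | step 22 | (3S,5R)-6-bromo-5-[(2-methoxypropan-2-yl)peroxy]-2-oxohept-6-en-3-yl acetate | C=C(Br)[C@H](OOC(C)(C)OC)C[C@H](OC(C)=O)C(C)=O
F7 | step 24 | (3S,5S)-6-methyl-3-(triethylsilyloxy)hept-6-en-1-yn-5-yl acetate | C#C[C@@H](O[Si](CC)(CC)CC)C[C@H](OC(C)=O)C(C)=C
F8 | step 24 | (3S,5S)-2-bromo-6-methyl-3-(triethylsilyloxy)hepta-1,6-dien-5-yl acetate | C=C(Br)[C@@H](O[Si](CC)(CC)CC)C[C@H](OC(C)=O)C(C)=C
F9 | step 24 | (3S,5S)-6-bromo-2-oxo-5-(triethylsilyloxy)hept-6-en-3-yl acetate | C=C(Br)[C@@H](O[Si](CC)(CC)CC)C[C@H](OC(C)=O)C(C)=O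
F10 | step 24 | coupled silyloxy ketone: core 23 joined C12–C13; C13=CH2; 14-OSiEt3; 16-OAc; C17 methyl ketone | C=C(CC[C@@H]1[C@@]2(C)CCC[C@@](C)(C(=O)OC)[C@@H]2[C@@H](O)C[C@@]1(C)O)[C@@H](O[Si](CC)(CC)CC)C[C@H](OC(C)=O)C(C)=O
F11 | step 24 | C14 allylic alcohol from F10 | C=C(CC[C@@H]1[C@@]2(C)CCC[C@@](C)(C(=O)OC)[C@@H]2[C@@H](O)C[C@@]1(C)O)[C@@H](O)C[C@H](OC(C)=O)C(C)=O
F12 | step 24 | C14 allylic mesylate from F11 | C=C(CC[C@@H]1[C@@]2(C)CCC[C@@](C)(C(=O)OC)[C@@H]2[C@@H](O)C[C@@]1(C)O)[C@@H](OS(C)(=O)=O)C[C@H](OC(C)=O)C(C)=O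
F13 | step 24 | hydroperoxy methyl ketal from F12 (mixture at C17) | C=C(CC[C@@H]1[C@@]2(C)CCC[C@@](C)(C(=O)OC)[C@@H]2[C@@H](O)C[C@@]1(C)O)[C@@H](OS(C)(=O)=O)C[C@H](OC(C)=O)C(C)(OC)OO
F14 | step 24 | core-bound methoxy dioxane: 17-OMe, 16-OAc, 14R (mixture at C17) | C=C(CC[C@@H]1[C@@]2(C)CCC[C@@](C)(C(=O)OC)[C@@H]2[C@@H](O)C[C@@]1(C)O)[C@H]1C[C@H](OC(C)=O)C(C)(OC)OO1
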